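**Retrosynthetic overview**

1. Labels: dihydrobenzofuran O1/C2/C3 fused to arene ring B; side chain C7 (carbinol CH on C5 of ring B), C8 (CH carrying guaiacyl ring C), C9 (CH2OH); ring A is the guaiacyl ring on C2. The target comes from a C7–C8 coupled diester by one double ester reduction (C9 and the C3 hydroxymethyl carbon are both carried as esters) and global desilylation.
2. C7–C8 is cut as an intermolecular Rh(II) donor/acceptor-carbene C–H insertion, an aldol surrogate that needs neither aldehyde nor enolate. The enabling feature: C7 is benzylic to ring B, oxygen-bearing and para to the ring oxygen O1, so the C7–H of an ArCH2–OSi precursor is the most hydridic accessible C–H of that fragment. C8 sits between guaiacyl ring C (donor) and C9 at the carboxyl level (acceptor), so it is the carbene carbon of a homovanillate-derived aryldiazoacetate. The chiral catalyst sets C7 and C8 (syn) in that one event.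
3. The same relation (oxygen-bearing benzylic C2 next to C3, which carries ring B and a carboxyl-level carbon) builds the dihydrofuran ring by the intramolecular version: 1,5 C–H insertion into the ArO–CH2–Ar methylene (C2–C3 bond), then C3 epimerization to trans. This is the only ring formed; rings A, B and C are bought.
4. Building blocks: 5-iodovanillin (ring B with O1, OMe, the C7 carbon, and iodide where C3 attaches), vanillin (ring A + C2), ethyl diazoacetate (C3 + its CH2OH carbon), methyl homovanillate (ring C + C8 + C9).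

Key step: step 11

Assumption: the hand of each chiral Rh(II) catalyst (steps 7 and 11) is assigned by analogy with the accepted selectivity models for these catalyst classes; should a trial run show the opposite sense, the mirror-image catalyst is used and nothing else changes.

**Route**

Step 1
Reactants: 1 vanillin (4-hydroxy-3-methoxybenzaldehyde)
Product: 2 3-methoxy-4-[(triisopropylsilyl)oxy]benzaldehyde
Conditions: TIPSCl, imidazole, DMF, 23 °C
Reagents that add atoms: triisopropylsilyl chloride, CC(C)[Si](Cl)(C(C)C)C(C)C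
Why: Imidazole-promoted O-silylation of the phenol gives a bulky aryl silyl ether that has no C–H bond prone to carbene insertion and is removable with fluoride at the end.

Step 2
Reactants: 2 3-methoxy-4-[(triisopropylsilyl)oxy]benzaldehyde
Product: 3 {3-methoxy-4-[(triisopropylsilyl)oxy]phenyl}methanol
Conditions: NaBH4, MeOH, 0 °C
Reagents that add atoms: none
Why: Borohydride 1,2-reduction of the aryl aldehyde should proceed cleanly at 0 °C, where the aryl TIPS ether is stable.

Step 3
Reactants: 3 {3-methoxy-4-[(triisopropylsilyl)oxy]phenyl}methanol; 4 5-iodovanillin (4-hydroxy-3-iodo-5-methoxybenzaldehyde)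
Product: 5 3-iodo-5-methoxy-4-({3-methoxy-4-[(triisopropylsilyl)oxy]benzyl}oxy)benzaldehyde
Conditions: PPh3, DIAD, THF, 0 → 23 °C
Reagents that add atoms: none
Why: Mitsunobu etherification, in which the acidic phenol of 4 (para-formyl, ortho-iodo) is alkylated by the activated electron-rich benzylic alcohol under neutral conditions that avoid the silyl transfer possible under carbonate alkylation.

Step 4
Reactants: 5 3-iodo-5-methoxy-4-({3-methoxy-4-[(triisopropylsilyl)oxy]benzyl}oxy)benzaldehyde
Product: 6 [3-iodo-5-methoxy-4-({3-methoxy-4-[(triisopropylsilyl)oxy]benzyl}oxy)phenyl]methanol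
Conditions: NaBH4, MeOH–THF, 0 °C
Reagents that add atoms: none
Why: Borohydride reduction of the aldehyde (which would otherwise trap the later carbene as a carbonyl ylide) leaves the aryl iodide, the benzyl ether and the silyl ether untouched.

Step 5
Reactants: 6 [3-iodo-5-methoxy-4-({3-methoxy-4-[(triisopropylsilyl)oxy]benzyl}oxy)phenyl]methanol
Product: 7 tert-butyl{[3-iodo-5-methoxy-4-({3-methoxy-4-[(triisopropylsilyl)oxy]benzyl}oxy)benzyl]oxy}dimethylsilane
Conditions: TBSCl, imidazole, CH2Cl2, 23 °C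
Reagents that add atoms: tert-butyldimethylsilyl chloride, CC(C)(C)[Si](C)(C)Cl
Why: O-silylation of the primary benzylic alcohol removes the O–H bond (a carbene trap) and installs the ArCH2–OSi methylene whose C–H bond is the reaction site of step 11.

Step 6
Reactants: 7 tert-butyl{[3-iodo-5-methoxy-4-({3-methoxy-4-[(triisopropylsilyl)oxy]benzyl}oxy)benzyl]oxy}dimethylsilane; 8 ethyl diazoacetate
Product: 9 ethyl 2-[5-({[tert-butyl(dimethyl)silyl]oxy}methyl)-3-methoxy-2-({3-methoxy-4-[(triisopropylsilyl)oxy]benzyl}oxy)phenyl]-2-diazoacetate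
Conditions: Pd(PPh3)4 (cat.), Ag2CO3, Et3N, toluene, 23 °C
Reagents that add atoms: none
Why: Pd(0)-catalysed cross-coupling of an aryl iodide with the C–H bond of ethyl diazoacetate (oxidative addition, base/silver-assisted palladation of the diazo carbon, reductive elimination) should give the aryldiazoacetate with the diazo group retained at room temperature.

Step 7
Reactants: 9 ethyl 2-[5-({[tert-butyl(dimethyl)silyl]oxy}methyl)-3-methoxy-2-({3-methoxy-4-[(triisopropylsilyl)oxy]benzyl}oxy)phenyl]-2-diazoacetate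
Product: 10 ethyl (2S,3R)-5-({[tert-butyl(dimethyl)silyl]oxy}methyl)-7-methoxy-2-{3-methoxy-4-[(triisopropylsilyl)oxy]phenyl}-2,3-dihydro-1-benzofuran-3-carboxylate (cis)
Conditions: Rh2(R-PTTL)4 (1 mol %), toluene, −78 °C
Reagents that add atoms: none
Why: Intramolecular Rh(II)-carbene 1,5 C–H insertion into the doubly activated ArO–CH2–Ar methylene closes the dihydrofuran ring; the chiral N-phthaloyl-tert-leucinate catalyst selects one enantiotopic hydrogen and so sets C2 (S), and the concerted insertion should deliver the cis ester kinetically, as is known for cis-2-aryl-3-alkoxycarbonyl-2,3-dihydrobenzofurans.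

Step 8
Reactants: 10 ethyl (2S,3R)-cis-dihydrobenzofuran-3-carboxylate
Product: 11 ethyl (2S,3S)-5-({[tert-butyl(dimethyl)silyl]oxy}methyl)-7-methoxy-2-{3-methoxy-4-[(triisopropylsilyl)oxy]phenyl}-2,3-dihydro-1-benzofuran-3-carboxylate (trans)
Conditions: DBU, toluene, 60 °C
Reagents that add atoms: none
Why: Base-mediated epimerization at C3 (α to the ester) should converge on the thermodynamically favoured trans isomer, while C2 is untouched because ring opening by β-elimination would be a disfavoured reverse 5-endo-trig process and the non-nucleophilic amine spares the aryl silyl ether.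

Step 9
Reactants: 12 methyl homovanillate (methyl 2-(4-hydroxy-3-methoxyphenyl)acetate)
Product: 13 methyl 2-{3-methoxy-4-[(triisopropylsilyl)oxy]phenyl}acetate
Conditions: TIPSCl, imidazole, DMF, 23 °C
Reagents that add atoms: triisopropylsilyl chloride, CC(C)[Si](Cl)(C(C)C)C(C)C
Why: Phenol O-silylation, for the same reasons as in step 1.

Step 10
Reactants: 13 methyl 2-{3-methoxy-4-[(triisopropylsilyl)oxy]phenyl}acetate
Product: 14 methyl 2-diazo-2-{3-methoxy-4-[(triisopropylsilyl)oxy]phenyl}acetate
Conditions: p-ABSA, DBU, MeCN, 0 → 23 °C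
Reagents that add atoms: 4-acetamidobenzenesulfonyl azide (p-ABSA), CC(=O)Nc1ccc(cc1)S(=O)(=O)N=[N+]=[N-]
Why: Regitz diazo transfer to the aryl-activated methylene of an arylacetate is the standard entry to donor/acceptor aryldiazoacetates.

Step 11
Reactants: 11 ethyl (2S,3S)-trans-dihydrobenzofuran-3-carboxylate bearing the 5-CH2OTBS group; 14 methyl 2-diazo-2-{3-methoxy-4-[(triisopropylsilyl)oxy]phenyl}acetate
Product: 15 ethyl (2S,3S)-5-[(1S,2S)-1-{[tert-butyl(dimethyl)silyl]oxy}-3-methoxy-2-{3-methoxy-4-[(triisopropylsilyl)oxy]phenyl}-3-oxopropyl]-7-methoxy-2-{3-methoxy-4-[(triisopropylsilyl)oxy]phenyl}-2,3-dihydro-1-benzofuran-3-carboxylate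
Conditions: Rh2(S-DOSP)4 (2 mol %), 14 (2.5 equiv, slow addition), 2,2-dimethylbutane–PhCF3, 23 °C
Reagents that add atoms: none
Why: The Rh(II) prolinate catalyst converts 14, with loss of N2, into a rhodium-bound donor/acceptor carbene (C8 between the guaiacyl donor and the ester acceptor), which inserts into one C–H bond of the ArCH2–OSi methylene of 11 through a concerted, asynchronous, hydride-transfer-like three-centre transition state that forms C7–C8 and moves the hydrogen to C8. The closest known reaction type is the catalytic asymmetric intermolecular C–H functionalization of benzyl and allyl silyl ethers with aryldiazoacetates, which gives syn β-silyloxy-α-aryl esters as aldol equivalents. No ring is closed. Both new stereocentres are catalyst-controlled: the choice of diastereotopic hydrogen fixes C7, the carbene face fixes C8, and the preferred transition-state arrangement (silyloxy group turned away from the catalyst wall) should give the syn relation, here (7S,8S) in the ester and (7S,8R) after reduction; C2 and C3 are too remote to interfere, and any product of the wrong sense is a separable diastereomer. The step needs site selectivity for C7–H, which the substrate secures because C7–H is secondary, benzylic, α-silyloxy and para to O1, whereas C2–H and C3–H are tertiary, shielded and inductively deactivated by the ester deliberately kept at C3, the methyl-ether and silyl C–H bonds are unactivated, the tri- and tetrasubstituted arenes resist cyclopropanation, and no O–H bond is present. Slow addition of excess 14 should suppress carbene dimerization.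

Step 12
Reactants: 15 C7–C8 coupled diester
Product: 16 (2R,3S)-3-{[tert-butyl(dimethyl)silyl]oxy}-3-[(2S,3R)-3-(hydroxymethyl)-7-methoxy-2-{3-methoxy-4-[(triisopropylsilyl)oxy]phenyl}-2,3-dihydro-1-benzofuran-5-yl]-2-{3-methoxy-4-[(triisopropylsilyl)oxy]phenyl}propan-1-ol
Conditions: DIBAL-H (excess), CH2Cl2, −78 → 0 °C; Rochelle salt work-up
Reagents that add atoms: none
Why: Hydride reduction converts both esters (C9 methyl ester and C3 ethyl ester) to primary alcohols in one operation under non-basic conditions, so the α-aryl centres C8 and C3 should keep their configuration and the silyl ethers survive.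

Step 13
Reactants: 16 tris-silyl diol
Product: 17 (1S,2R)-1-[(2S,3R)-2-(4-hydroxy-3-methoxyphenyl)-3-(hydroxymethyl)-7-methoxy-2,3-dihydro-1-benzofuran-5-yl]-2-(4-hydroxy-3-methoxyphenyl)propane-1,3-diol (target)
Conditions: TBAF, AcOH, THF, 0 → 23 °C
Reagents that add atoms: none
Why: Fluoride-mediated cleavage removes the two aryl TIPS ethers and the benzylic TBS ether, and the acetic acid buffer keeps the liberated phenols protonated so that base-triggered quinone-methide pathways and epimerization are avoided.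

**Compound list**

1 | vanillin | O=Cc1ccc(O)c(OC)c1 | starting material
2 | 3-methoxy-4-[(triisopropylsilyl)oxy]benzaldehyde | O=Cc1ccc(O[Si](C(C)C)(C(C)C)C(C)C)c(OC)c1 | intermediate
3 | {3-methoxy-4-[(triisopropylsilyl)oxy]phenyl}methanol | OCc1ccc(O[Si](C(C)C)(C(C)C)C(C)C)c(OC)c1 | intermediate
4 | 5-iodovanillin | O=Cc1cc(I)c(O)c(OC)c1 | starting material
5 | 3-iodo-5-methoxy-4-({3-methoxy-4-[(triisopropylsilyl)oxy]benzyl}oxy)benzaldehyde | O=Cc1cc(I)c(OCc2ccc(O[Si](C(C)C)(C(C)C)C(C)C)c(OC)c2)c(OC)c1 | intermediate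
6 | [3-iodo-5-methoxy-4-({3-methoxy-4-[(triisopropylsilyl)oxy]benzyl}oxy)phenyl]methanol | OCc1cc(I)c(OCc2ccc(O[Si](C(C)C)(C(C)C)C(C)C)c(OC)c2)c(OC)c1 | intermediate
7 | tert-butyl{[3-iodo-5-methoxy-4-({3-methoxy-4-[(triisopropylsilyl)oxy]benzyl}oxy)benzyl]oxy}dimethylsilane | CC(C)(C)[Si](C)(C)OCc1cc(I)c(OCc2ccc(O[Si](C(C)C)(C(C)C)C(C)C)c(OC)c2)c(OC)c1 | intermediate
8 | ethyl diazoacetate | CCOC(=O)C=[N+]=[N-] | starting material
9 | ethyl 2-[5-({[tert-butyl(dimethyl)silyl]oxy}methyl)-3-methoxy-2-({3-methoxy-4-[(triisopropylsilyl)oxy]benzyl}oxy)phenyl]-2-diazoacetate | CCOC(=O)C(=[N+]=[N-])c1cc(CO[Si](C)(C)C(C)(C)C)cc(OC)c1OCc1ccc(O[Si](C(C)C)(C(C)C)C(C)C)c(OC)c1 | intermediate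
10 | ethyl (2S,3R)-5-({[tert-butyl(dimethyl)silyl]oxy}methyl)-7-methoxy-2-{3-methoxy-4-[(triisopropylsilyl)oxy]phenyl}-2,3-dihydro-1-benzofuran-3-carboxylate (cis) | COc1cc([C@H]2Oc3c(OC)cc(CO[Si](C)(C)C(C)(C)C)cc3[C@H]2C(=O)OCC)ccc1O[Si](C(C)C)(C(C)C)C(C)C | intermediate
11 | ethyl (2S,3S)-5-({[tert-butyl(dimethyl)silyl]oxy}methyl)-7-methoxy-2-{3-methoxy-4-[(triisopropylsilyl)oxy]phenyl}-2,3-dihydro-1-benzofuran-3-carboxylate (trans) | COc1cc([C@H]2Oc3c(OC)cc(CO[Si](C)(C)C(C)(C)C)cc3[C@@H]2C(=O)OCC)ccc1O[Si](C(C)C)(C(C)C)C(C)C | intermediate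
12 | methyl homovanillate | COC(=O)Cc1ccc(O)c(OC)c1 | starting material
13 | methyl 2-{3-methoxy-4-[(triisopropylsilyl)oxy]phenyl}acetate | COC(=O)Cc1ccc(O[Si](C(C)C)(C(C)C)C(C)C)c(OC)c1 | intermediate
14 | methyl 2-diazo-2-{3-methoxy-4-[(triisopropylsilyl)oxy]phenyl}acetate | COC(=O)C(=[N+]=[N-])c1ccc(O[Si](C(C)C)(C(C)C)C(C)C)c(OC)c1 | intermediate
15 | ethyl (2S,3S)-5-[(1S,2S)-1-{[tert-butyl(dimethyl)silyl]oxy}-3-methoxy-2-{3-methoxy-4-[(triisopropylsilyl)oxy]phenyl}-3-oxopropyl]-7-methoxy-2-{3-methoxy-4-[(triisopropylsilyl)oxy]phenyl}-2,3-dihydro-1-benzofuran-3-carboxylate | COc1cc([C@H]2Oc3c(OC)cc([C@@H](O[Si](C)(C)C(C)(C)C)[C@@H](C(=O)OC)c4ccc(O[Si](C(C)C)(C(C)C)C(C)C)c(OC)c4)cc3[C@@H]2C(=O)OCC)ccc1O[Si](C(C)C)(C(C)C)C(C)C | intermediate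
16 | (2R,3S)-3-{[tert-butyl(dimethyl)silyl]oxy}-3-[(2S,3R)-3-(hydroxymethyl)-7-methoxy-2-{3-methoxy-4-[(triisopropylsilyl)oxy]phenyl}-2,3-dihydro-1-benzofuran-5-yl]-2-{3-methoxy-4-[(triisopropylsilyl)oxy]phenyl}propan-1-ol | COc1cc([C@H]2Oc3c(OC)cc([C@@H](O[Si](C)(C)C(C)(C)C)[C@@H](CO)c4ccc(O[Si](C(C)C)(C(C)C)C(C)C)c(OC)c4)cc3[C@@H]2CO)ccc1O[Si](C(C)C)(C(C)C)C(C)C | intermediate
17 | (1S,2R)-1-[(2S,3R)-2-(4-hydroxy-3-methoxyphenyl)-3-(hydroxymethyl)-7-methoxy-2,3-dihydro-1-benzofuran-5-yl]-2-(4-hydroxy-3-methoxyphenyl)propane-1,3-diol | COc1cc([C@H]2Oc3c(OC)cc([C@@H](O)[C@@H](CO)c4ccc(O)c(OC)c4)cc3[C@@H]2CO)ccc1O | target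

**Step count and risk**

Total steps: 13. Longest linear sequence: 11 steps (steps 1–8, then 11–13).

Steps most likely to fail:

1. Step 11 (key C–H insertion). The carbene may insert at a competing C–H site (C2–H of the dihydrofuran or an aryl methyl ether), dimerize faster than it reacts with the bulky substrate, or show eroded catalyst control of the C7/C8 sense. Fallback (auxiliary-controlled Evans syn-aldol), setting out from 11 and 13 and returning at 17: the benzylic TBS ether of 11 is removed selectively with CSA in MeOH to give the primary benzylic alcohol F1, which MnO2 in CH2Cl2 oxidizes to the 5-formyl dihydrobenzofuran ester F2. In parallel, ester 13 is hydrolysed with Me3SnOH (1,2-dichloroethane, 80 °C) to 2-{3-methoxy-4-[(triisopropylsilyl)oxy]phenyl}acetic acid F3, which is coupled with (S)-4-benzyloxazolidin-2-one (DCC, DMAP, CH2Cl2) to the N-arylacetyl oxazolidinone F4. Soft enolization of F4 with Bu2BOTf/i-Pr2NEt (CH2Cl2, −78 → 0 °C) and addition of F2 should give, through the chair-like boron aldol transition state, the syn adduct F5 with the (7S,8S) configuration dictated by the (S)-auxiliary. LiBH4 (THF–MeOH, 0 °C) then cleaves the auxiliary reductively and reduces the ethyl ester to give the bis-TIPS triol F6, and TBAF/AcOH in THF gives 17.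

2. Step 6 (Pd-catalysed diazoacetate coupling). Oxidative addition and palladation may be slow at the ortho-alkoxy aryl iodide, and Pd- or Ag-induced loss of the diazo group may consume ethyl diazoacetate or the product. Fallback (arylation first, diazo transfer second), setting out from 7 and returning at 9: Negishi-type coupling of 7 with commercial (2-ethoxy-2-oxoethyl)zinc bromide (Reformatsky reagent; Pd(dba)2/XPhos, THF, 23 → 50 °C) gives the ethyl arylacetate F7, and Regitz diazo transfer (p-ABSA, DBU, MeCN) converts F7 into 9.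

3. Step 7 (enantioselective ring-forming insertion). Discrimination of the enantiotopic hydrogens may be insufficient on this more heavily substituted aryl ring, the catalyst may give part of the trans ester directly with a different selectivity, and the carbene may dimerize. Fallback (racemic ring formation and resolution instead of catalyst control), setting out from 9 and returning at 11: Rh2(OAc)4 in CH2Cl2 gives the racemic cis ester, that is 10 together with its enantiomer F8. DBU equilibration as in step 8 gives the racemic trans ester, that is 11 together with its enantiomer F9. Preparative chromatography on a chiral stationary phase then separates the two and returns 11.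

**Further compounds**

F1 | step 11 | ethyl (2S,3S)-5-(hydroxymethyl)-7-methoxy-2-{3-methoxy-4-[(triisopropylsilyl)oxy]phenyl}-2,3-dihydro-1-benzofuran-3-carboxylate | COc1cc([C@H]2Oc3c(OC)cc(CO)cc3[C@@H]2C(=O)OCC)ccc1O[Si](C(C)C)(C(C)C)C(C)C
F2 | step 11 | ethyl (2S,3S)-5-formyl-7-methoxy-2-{3-methoxy-4-[(triisopropylsilyl)oxy]phenyl}-2,3-dihydro-1-benzofuran-3-carboxylate | COc1cc([C@H]2Oc3c(OC)cc(C=O)cc3[C@@H]2C(=O)OCC)ccc1O[Si](C(C)C)(C(C)C)C(C)C
F3 | step 11 | 2-{3-methoxy-4-[(triisopropylsilyl)oxy]phenyl}acetic acid | OC(=O)Cc1ccc(O[Si](C(C)C)(C(C)C)C(C)C)c(OC)c1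
F4 | step 11 | (4S)-4-benzyl-3-(2-{3-methoxy-4-[(triisopropylsilyl)oxy]phenyl}acetyl)-1,3-oxazolidin-2-one | O=C1OC[C@H](Cc2ccccc2)N1C(=O)Cc1ccc(O[Si](C(C)C)(C(C)C)C(C)C)c(OC)c1
F5 | step 11 | ethyl (2S,3S)-5-[(1S,2S)-3-[(4S)-4-benzyl-2-oxo-1,3-oxazolidin-3-yl]-1-hydroxy-2-{3-methoxy-4-[(triisopropylsilyl)oxy]phenyl}-3-oxopropyl]-7-methoxy-2-{3-methoxy-4-[(triisopropylsilyl)oxy]phenyl}-2,3-dihydro-1-benzofuran-3-carboxylate | COc1cc([C@H]2Oc3c(OC)cc([C@@H](O)[C@@H](C(=O)N5[C@@H](Cc6ccccc6)COC5=O)c4ccc(O[Si](C(C)C)(C(C)C)C(C)C)c(OC)c4)cc3[C@@H]2C(=O)OCC)ccc1O[Si](C(C)C)(C(C)C)C(C)C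
F6 | step 11 | (1S,2R)-1-[(2S,3R)-3-(hydroxymethyl)-7-methoxy-2-{3-methoxy-4-[(triisopropylsilyl)oxy]phenyl}-2,3-dihydro-1-benzofuran-5-yl]-2-{3-methoxy-4-[(triisopropylsilyl)oxy]phenyl}propane-1,3-diol | COc1cc([C@H]2Oc3c(OC)cc([C@@H](O)[C@@H](CO)c4ccc(O[Si](C(C)C)(C(C)C)C(C)C)c(OC)c4)cc3[C@@H]2CO)ccc1O[Si](C(C)C)(C(C)C)C(C)C
F7 | step 6 | ethyl 2-[5-({[tert-butyl(dimethyl)silyl]oxy}methyl)-3-methoxy-2-({3-methoxy-4-[(triisopropylsilyl)oxy]benzyl}oxy)phenyl]acetate | CCOC(=O)Cc1cc(CO[Si](C)(C)C(C)(C)C)cc(OC)c1OCc1ccc(O[Si](C(C)C)(C(C)C)C(C)C)c(OC)c1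
F8 | step 7 | ethyl (2R,3S)-5-({[tert-butyl(dimethyl)silyl]oxy}methyl)-7-methoxy-2-{3-methoxy-4-[(triisopropylsilyl)oxy]phenyl}-2,3-dihydro-1-benzofuran-3-carboxylate (enantiomer of 10) | COc1cc([C@@H]2Oc3c(OC)cc(CO[Si](C)(C)C(C)(C)C)cc3[C@@H]2C(=O)OCC)ccc1O[Si](C(C)C)(C(C)C)C(C)C
F9 | step 7 | ethyl (2R,3R)-5-({[tert-butyl(dimethyl)silyl]oxy}methyl)-7-methoxy-2-{3-methoxy-4-[(triisopropylsilyl)oxy]phenyl}-2,3-dihydro-1-benzofuran-3-carboxylate (enantiomer of 11) | COc1cc([C@@H]2Oc3c(OC)cc(CO[Si](C)(C)C(C)(C)C)cc3[C@H]2C(=O)OCC)ccc1O[Si](C(C)C)(C(C)C)C(C)C
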